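With decalin numbering (C1 carboxyl-bearing, C4a/C8a ring fusion, C5 side-chain carbon), ring A is cut across C4–C4a and C1–C8a into a C1–C4 diene and the C4a=C8a alkene of a ring-B enone. The key step, an intramolecular Diels–Alder reaction of a (Z)-dienyl 2-methyl-3-oxocyclohexenecarboxylate, closes ring A, creates both quaternary ring-fusion carbons and fixes C1 in one operation. It exploits the cis relation of the C1 carboxyl carbon and the C8a methyl carbon: both are joined through oxygen as a γ-lactone tether (C8a–C(=O)–O–CH2–C1), later reduced to CH3 and oxidised to CO2H. The racemic adduct is resolved with a ketoreductase.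

Key step: step 5

Remark (assumptions): a commercial ketoreductase panel is assumed to contain an enzyme that reduces only the (1R,4aR,8aR)-enantiomer of 8, and (R,R)-(salen)Co(OAc) is assumed to be the matched catalyst antipode for epoxide 22; all locants are the decalin locants defined above.

Step 1
Reactants: 1 (2Z)-3-methylpent-2-en-4-yn-1-ol
Product: 2 (2Z)-3-methylpenta-2,4-dien-1-ol
Conditions: H2 (1 atm), Pd/CaCO3 poisoned with Pb(OAc)2 (Lindlar catalyst), quinoline, EtOAc, 0 °C to rt
Reagents that add atoms: none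
Why: Lindlar semi-hydrogenation should stop the terminal alkyne at the alkene and leave the trisubstituted Z-alkene untouched, so the Z-diene geometry needed in step 5 comes from the starting material.

Step 2
Reactants: 3 2-methylcyclohexane-1,3-dione
Product: 4 2-methyl-3-oxocyclohex-1-en-1-yl trifluoromethanesulfonate
Conditions: Tf2O, pyridine, CH2Cl2, −78 to 0 °C
Reagents that add atoms: trifluoromethanesulfonic anhydride O=S(=O)(OS(=O)(=O)C(F)(F)F)C(F)(F)F
Why: O-sulfonylation of the enolised symmetric 1,3-dione should give the β-triflyloxy enone as the only possible regioisomer.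

Step 3
Reactants: 4 2-methyl-3-oxocyclohex-1-en-1-yl trifluoromethanesulfonate
Product: 6 2-methyl-3-oxocyclohex-1-ene-1-carboxylic acid, via mixed acetic anhydride 5 (not isolated)
Conditions: CO (1 atm), Pd(OAc)2 (5 mol%), dppf, KOAc, DMSO, rt to 50 °C; then aqueous HCl
Reagents that add atoms: carbon monoxide [C-]#[O+]; potassium acetate CC(=O)[O-].[K+]
Why: Palladium-catalysed hydroxycarbonylation of an enol triflate (oxidative addition to zerovalent palladium, CO insertion, capture of the acyl palladium by acetate) should give the mixed anhydride, which water cleaves at the unhindered acetyl carbonyl on work-up.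

Step 4
Reactants: 6 2-methyl-3-oxocyclohex-1-ene-1-carboxylic acid; 2 (2Z)-3-methylpenta-2,4-dien-1-ol
Product: 7 (2Z)-3-methylpenta-2,4-dien-1-yl 2-methyl-3-oxocyclohex-1-ene-1-carboxylate
Conditions: EDC·HCl, DMAP (cat.), CH2Cl2, 0 °C to rt
Reagents that add atoms: none
Why: Steglich esterification should join the acid and the primary allylic alcohol under metal-free, near-neutral conditions that cannot scramble the Z-alkene.

Step 5
Reactants: 7 (2Z)-3-methylpenta-2,4-dien-1-yl 2-methyl-3-oxocyclohex-1-ene-1-carboxylate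
Product: 8 racemic γ-lactone of (1S*,4aS*,8aS*)-1-(hydroxymethyl)-2,4a-dimethyl-5-oxo-1,4,4a,5,6,7,8,8a-octahydronaphthalene-8a-carboxylic acid
Conditions: o-xylene (0.01 M), BHT (cat.), 140 °C, argon
Reagents that add atoms: none
Why: Thermal, concerted, suprafacial [4+2] cycloaddition of normal electron demand in which the Z-diene (C1–C4) adds to the C4a=C8a bond of ring B, a tetrasubstituted alkene activated at both ends (ring ketone on C4a, tether ester on C8a); the closest known reaction type is the intramolecular Diels–Alder reaction of ester-tethered nona-1,3,8-trienes such as pentadienyl fumarates. Ring A is closed as the six-membered cycloadduct ring (bonds C4–C4a and C1–C8a), and the γ-lactone is closed at the same time as the five-membered ring carried by the three-atom tether (fused mode). C4a and C8a come out cis because the alkene geometry of ring B is transferred suprafacially, so the 4a-methyl and the lactone carbonyl (the future 8a-methyl) share one face and ring B takes the other. C1 is controlled by the Z-diene: a tether on the inside position of the diene terminus can reach the dienophile only in the arrangement with ring B endo, which gives the cis-fused lactone, so the C1 CH2O is cis to the C8a carbonyl. The step needs regioselectivity (C1 to C8a, C4 to C4a), which the short tether enforces, and enough rate to outrun [1,5]-hydrogen shift of the Z-dienyl unit, which the double activation of the dienophile and high dilution are meant to secure. No absolute control is exerted, so 8 should form as the racemate and is resolved in step 6.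

Step 6
Reactants: 8 racemic γ-lactone of (1S*,4aS*,8aS*)-1-(hydroxymethyl)-2,4a-dimethyl-5-oxo-1,4,4a,5,6,7,8,8a-octahydronaphthalene-8a-carboxylic acid
Product: 9 γ-lactone of (1S,4aS,8aS)-1-(hydroxymethyl)-2,4a-dimethyl-5-oxo-1,4,4a,5,6,7,8,8a-octahydronaphthalene-8a-carboxylic acid
Conditions: ketoreductase (commercial panel enzyme), NADP+ (cat.), i-PrOH, phosphate buffer pH 7 with DMSO, 30 °C, run to half conversion; chromatography
Reagents that add atoms: none
Why: Enzymatic kinetic resolution: ketoreductases usually discriminate well between the enantiomers of bicyclic cyclohexanones with an α-quaternary carbon, so reduction of only the (1R,4aR,8aR)-ketone should leave 9 untouched and fix the absolute configuration of C1, C4a and C8a.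

Step 7
Reactants: 9 γ-lactone of (1S,4aS,8aS)-1-(hydroxymethyl)-2,4a-dimethyl-5-oxo-1,4,4a,5,6,7,8,8a-octahydronaphthalene-8a-carboxylic acid
Product: 10 γ-lactone of (1S,2R,4aS,8aS)-1-(hydroxymethyl)-2,4a-dimethyl-5-oxodecahydronaphthalene-8a-carboxylic acid
Conditions: Mn(dpm)3 (10 mol%, trivalent manganese), PhSiH3, t-BuOOH, i-PrOH, rt
Reagents that add atoms: none
Why: Metal-hydride hydrogen atom transfer (MHAT) hydrogenation: H-atom transfer to C3 gives the tertiary C2 radical, which should accept the second hydrogen axially on the lactone face, so the 2-methyl becomes equatorial and trans to the C1 CH2O (2R); its epimer would be 1,3-diaxial to the C8a carbonyl carbon.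

Step 8
Reactants: 10 γ-lactone of (1S,2R,4aS,8aS)-1-(hydroxymethyl)-2,4a-dimethyl-5-oxodecahydronaphthalene-8a-carboxylic acid
Product: 12 γ-lactone of (1S,2R,4aS,8aS)-1-(hydroxymethyl)-2,4a-dimethyl-5-(trifluoromethanesulfonyloxy)-1,2,3,4,4a,7,8,8a-octahydronaphthalene-8a-carboxylic acid, via potassium enolate 11 (not isolated)
Conditions: KHMDS, THF, −78 °C; then PhNTf2, −78 to 0 °C
Reagents that add atoms: N-phenylbis(trifluoromethanesulfonimide) O=S(=O)(N(c1ccccc1)S(=O)(=O)C(F)(F)F)C(F)(F)F
Why: Only C6 carries α-hydrogens (C4a is quaternary and the lactone carbonyl sits on quaternary C8a), so enolisation and O-triflation should give a single enol triflate with the C5=C6 double bond of the target.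

Step 9
Reactants: 13 5-bromo-2-methylpent-2-ene
Product: 14 (4-methylpent-3-en-1-yl)zinc bromide (THF solution, used directly)
Conditions: Zn dust, LiCl, I2 (cat.), THF, 40 °C
Reagents that add atoms: zinc [Zn]
Why: LiCl-mediated direct insertion of zinc into the primary alkyl bromide should give the alkylzinc halide without touching the trisubstituted alkene.

Step 10
Reactants: 12 γ-lactone of (1S,2R,4aS,8aS)-1-(hydroxymethyl)-2,4a-dimethyl-5-(trifluoromethanesulfonyloxy)-1,2,3,4,4a,7,8,8a-octahydronaphthalene-8a-carboxylic acid; 14 (4-methylpent-3-en-1-yl)zinc bromide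
Product: 15 γ-lactone of (1S,2R,4aR,8aS)-1-(hydroxymethyl)-2,4a-dimethyl-5-(4-methylpent-3-en-1-yl)-1,2,3,4,4a,7,8,8a-octahydronaphthalene-8a-carboxylic acid
Conditions: Pd(dppf)Cl2 (5 mol%), THF, 50 °C
Reagents that add atoms: none
Why: Negishi sp2–sp3 coupling of the alkenyl triflate with the primary alkylzinc reagent should install the side chain at C5; the lactone is inert to organozinc and the bidentate ligand suppresses β-hydride elimination.

Step 11
Reactants: 15 γ-lactone of (1S,2R,4aR,8aS)-1-(hydroxymethyl)-2,4a-dimethyl-5-(4-methylpent-3-en-1-yl)-1,2,3,4,4a,7,8,8a-octahydronaphthalene-8a-carboxylic acid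
Product: 16 the corresponding lactol (1S,2R,4aR,8aS; C8a–CH(OH)–O–CH2–C1, anomeric mixture)
Conditions: i-Bu2AlH (1.2 equiv), CH2Cl2, −78 °C; aqueous Rochelle salt
Reagents that add atoms: none
Why: Half-reduction of a γ-lactone to the lactol at low temperature is standard, leaves the alkenes alone, and the anomeric mixture is irrelevant because this carbon becomes CH3 in step 12.

Step 12
Reactants: 16 lactol (1S,2R,4aR,8aS)
Product: 18 [(1S,2R,4aR,8aR)-2,4a,8a-trimethyl-5-(4-methylpent-3-en-1-yl)-1,2,3,4,4a,7,8,8a-octahydronaphthalen-1-yl]methanol, via hydroxy aldehyde hydrazone 17 (not isolated)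
Conditions: N2H4·H2O, KOH, diethylene glycol, 130 °C, then 200 °C with removal of water
Reagents that add atoms: none
Why: Wolff–Kishner reduction: the lactol opens to the non-enolisable C8a aldehyde, whose hydrazone should lose N2 under base to leave the 8a-methyl group and the free C1 CH2OH; the isolated trisubstituted alkenes are inert.

Step 13
Reactants: 18 [(1S,2R,4aR,8aR)-2,4a,8a-trimethyl-5-(4-methylpent-3-en-1-yl)-1,2,3,4,4a,7,8,8a-octahydronaphthalen-1-yl]methanol
Product: 20 (1S,2R,4aR,8aR)-2,4a,8a-trimethyl-5-(4-methylpent-3-en-1-yl)-1,2,3,4,4a,7,8,8a-octahydronaphthalene-1-carboxylic acid, via aldehyde 19 (not isolated)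
Conditions: TEMPO (cat.), PhI(OAc)2, MeCN/H2O, rt
Reagents that add atoms: water O
Why: Oxoammonium oxidation of the primary alcohol through the aldehyde hydrate should give the acid without touching the alkenes; C1 already has the thermodynamically preferred configuration (equatorial, trans to the 2-methyl), so enolisation of 19 cannot erode it.

Step 14
Reactants: 21 (S)-glycidol [(2S)-oxiran-2-ylmethanol]
Product: 22 (R)-glycidyl acetate [(2R)-oxiran-2-ylmethyl acetate]
Conditions: Ac2O, Et3N, DMAP (cat.), CH2Cl2, 0 °C
Reagents that add atoms: acetic anhydride CC(=O)OC(C)=O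
Why: O-acetylation does not touch the stereocentre; the descriptor changes from S to R only because the CIP priorities change.

Step 15
Reactants: 20 (1S,2R,4aR,8aR)-2,4a,8a-trimethyl-5-(4-methylpent-3-en-1-yl)-1,2,3,4,4a,7,8,8a-octahydronaphthalene-1-carboxylic acid; 22 (R)-glycidyl acetate
Product: 23 (2S)-3-(acetyloxy)-2-hydroxypropyl (1S,2R,4aR,8aR)-2,4a,8a-trimethyl-5-(4-methylpent-3-en-1-yl)-1,2,3,4,4a,7,8,8a-octahydronaphthalene-1-carboxylate (target)
Conditions: (R,R)-(salen)Co(OAc) (trivalent cobalt; salen = N,N′-bis(3,5-di-tert-butylsalicylidene)cyclohexane-1,2-diamine dianion; 5 mol%), i-Pr2NEt, MTBE, rt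
Reagents that add atoms: none
Why: Lewis-acid-catalysed addition of the carboxylic acid to the terminal epoxide carbon should give the 1,3-diacylglycerol with free 2-OH directly; the glycerol stereocentre is not a reaction centre and is carried over from (S)-glycidol, and the mild conditions avoid acyl migration.

Compound list
1 | (2Z)-3-methylpent-2-en-4-yn-1-ol | C#C/C(C)=C\CO | starting material
2 | (2Z)-3-methylpenta-2,4-dien-1-ol | C=C/C(C)=C\CO | intermediate
3 | 2-methylcyclohexane-1,3-dione | CC1C(=O)CCCC1=O | starting material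
4 | 2-methyl-3-oxocyclohex-1-en-1-yl trifluoromethanesulfonate | CC1=C(OS(=O)(=O)C(F)(F)F)CCCC1=O | intermediate
5 | acetic 2-methyl-3-oxocyclohex-1-ene-1-carboxylic anhydride (not isolated) | CC(=O)OC(=O)C1=C(C)C(=O)CCC1 | intermediate
6 | 2-methyl-3-oxocyclohex-1-ene-1-carboxylic acid | CC1=C(C(=O)O)CCCC1=O | intermediate
7 | (2Z)-3-methylpenta-2,4-dien-1-yl 2-methyl-3-oxocyclohex-1-ene-1-carboxylate | CC1=C(C(=O)OC/C=C(/C)C=C)CCCC1=O | intermediate
8 | racemic γ-lactone of (1S*,4aS*,8aS*)-1-(hydroxymethyl)-2,4a-dimethyl-5-oxo-1,4,4a,5,6,7,8,8a-octahydronaphthalene-8a-carboxylic acid (lactone cis-fused, 4a-methyl cis to the lactone carbonyl; both enantiomers) | O=C1OC[C@H]2C(C)=CC[C@]3(C)C(=O)CCC[C@]123.O=C1OC[C@@H]2C(C)=CC[C@@]3(C)C(=O)CCC[C@@]123 | intermediate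
9 | γ-lactone of (1S,4aS,8aS)-1-(hydroxymethyl)-2,4a-dimethyl-5-oxo-1,4,4a,5,6,7,8,8a-octahydronaphthalene-8a-carboxylic acid | O=C1OC[C@H]2C(C)=CC[C@]3(C)C(=O)CCC[C@]123 | intermediate
10 | γ-lactone of (1S,2R,4aS,8aS)-1-(hydroxymethyl)-2,4a-dimethyl-5-oxodecahydronaphthalene-8a-carboxylic acid | O=C1OC[C@H]2[C@H](C)CC[C@]3(C)C(=O)CCC[C@]123 | intermediate
11 | potassium C5–C6 enolate of 10 (not isolated) | O=C1OC[C@H]2[C@H](C)CC[C@]3(C)C([O-])=CCC[C@]123.[K+] | intermediate
12 | γ-lactone of (1S,2R,4aS,8aS)-1-(hydroxymethyl)-2,4a-dimethyl-5-(trifluoromethanesulfonyloxy)-1,2,3,4,4a,7,8,8a-octahydronaphthalene-8a-carboxylic acid | O=C1OC[C@H]2[C@H](C)CC[C@]3(C)C(OS(=O)(=O)C(F)(F)F)=CCC[C@]123 | intermediate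
13 | 5-bromo-2-methylpent-2-ene | CC(C)=CCCBr | starting material
14 | (4-methylpent-3-en-1-yl)zinc bromide | CC(C)=CCC[Zn]Br | intermediate
15 | γ-lactone of (1S,2R,4aR,8aS)-1-(hydroxymethyl)-2,4a-dimethyl-5-(4-methylpent-3-en-1-yl)-1,2,3,4,4a,7,8,8a-octahydronaphthalene-8a-carboxylic acid | O=C1OC[C@H]2[C@H](C)CC[C@]3(C)C(CCC=C(C)C)=CCC[C@]123 | intermediate
16 | lactol of 15 (1S,2R,4aR,8aS; C8a–CH(OH)–O–CH2–C1, anomeric mixture) | OC1OC[C@H]2[C@H](C)CC[C@]3(C)C(CCC=C(C)C)=CCC[C@]123 | intermediate
17 | hydrazone of (1S,2R,4aR,8aS)-1-(hydroxymethyl)-2,4a-dimethyl-5-(4-methylpent-3-en-1-yl)-1,2,3,4,4a,7,8,8a-octahydronaphthalene-8a-carbaldehyde (not isolated) | OC[C@H]1[C@H](C)CC[C@]2(C)C(CCC=C(C)C)=CCC[C@]12C=NN | intermediate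
18 | [(1S,2R,4aR,8aR)-2,4a,8a-trimethyl-5-(4-methylpent-3-en-1-yl)-1,2,3,4,4a,7,8,8a-octahydronaphthalen-1-yl]methanol | OC[C@H]1[C@H](C)CC[C@]2(C)C(CCC=C(C)C)=CCC[C@]12C | intermediate
19 | (1S,2R,4aR,8aR)-2,4a,8a-trimethyl-5-(4-methylpent-3-en-1-yl)-1,2,3,4,4a,7,8,8a-octahydronaphthalene-1-carbaldehyde (not isolated) | O=C[C@H]1[C@H](C)CC[C@]2(C)C(CCC=C(C)C)=CCC[C@]12C | intermediate
20 | (1S,2R,4aR,8aR)-2,4a,8a-trimethyl-5-(4-methylpent-3-en-1-yl)-1,2,3,4,4a,7,8,8a-octahydronaphthalene-1-carboxylic acid | OC(=O)[C@H]1[C@H](C)CC[C@]2(C)C(CCC=C(C)C)=CCC[C@]12C | intermediate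
21 | (S)-glycidol | OC[C@H]1CO1 | starting material
22 | (R)-glycidyl acetate | CC(=O)OC[C@H]1CO1 | intermediate
23 | (2S)-3-(acetyloxy)-2-hydroxypropyl (1S,2R,4aR,8aR)-2,4a,8a-trimethyl-5-(4-methylpent-3-en-1-yl)-1,2,3,4,4a,7,8,8a-octahydronaphthalene-1-carboxylate | CC(=O)OC[C@H](O)COC(=O)[C@H]1[C@H](C)CC[C@]2(C)C(CCC=C(C)C)=CCC[C@]12C | target

Total step count: 15. Longest linear sequence: 12 steps (steps 2–8, 10–13 and 15, from 3).

Steps most likely to fail

Step 5 (key step). The cycloaddition of the Z-diene onto the tetrasubstituted dienophile may be too slow, so that [1,5]-hydrogen shift of the Z-dienyl unit or oligomerisation consumes the triene. The fallback sets out from 6 and comes back at 8. Purchased (2E)-3-methylpent-2-en-4-yn-1-ol F1 would be semi-hydrogenated as in step 1 to (2E)-3-methylpenta-2,4-dien-1-ol F2, and F2 esterified with 6 as in step 4 to (2E)-3-methylpenta-2,4-dien-1-yl 2-methyl-3-oxocyclohex-1-ene-1-carboxylate F3. Heating F3 (toluene, 110 °C, high dilution) should then give 8. The E-diene has no inside substituent, cannot undergo the [1,5]-shift and reaches the s-cis conformer easily. The price is that the cis fusion of the lactone is no longer enforced by geometry; it would rest on a preference for the transition state with ring B exo, away from the C2 methyl of the diene, and a chromatographic separation of ring-fusion isomers may be needed.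

Step 6. The enzyme panel may not accept the hindered α-quaternary ketone, or may reduce both enantiomers at similar rates. The fallback sets out from 8 and comes back at 9 by covalent resolution. Ketalisation of 8 with (1R,2R)-1,2-diphenylethane-1,2-diol (as its bis-trimethylsilyl ether, TMSOTf cat., CH2Cl2, −40 °C) should give the spiro-ketal of the wanted enantiomer F4 and the diastereomeric spiro-ketal of the unwanted enantiomer F5. Because the diol is C2-symmetric, no further stereocentre arises and only these two diastereomers form; they would be separated by chromatography or crystallisation. Hydrolysis of F4 (aqueous HCl, THF) returns 9.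

Step 7. Hydrogen delivery to the C2 radical may occur from the wrong face, giving poor selectivity at C2. The fallback sets out from 9 and comes back at 10 and replaces radical control by a directed hydrogenation. Aminolysis of the lactone with pyrrolidine (neat, 60 °C) should give the hydroxy pyrrolidine amide F6. Hydrogenation of F6 with [Ir(cod)(PCy3)(py)]PF6 under H2 in CH2Cl2 would be directed by the C1 CH2OH and the C8a amide carbonyl, which both lie on the face of the 4a-methyl, so hydrogen reaches C2 from that face to give the saturated hydroxy amide F7. Acid (TsOH, toluene, 80 °C) then relactonises F7 to 10.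

Further compounds
F1 | step 5 | (2E)-3-methylpent-2-en-4-yn-1-ol (purchased) | C#C/C(C)=C/CO
F2 | step 5 | (2E)-3-methylpenta-2,4-dien-1-ol | C=C/C(C)=C/CO
F3 | step 5 | (2E)-3-methylpenta-2,4-dien-1-yl 2-methyl-3-oxocyclohex-1-ene-1-carboxylate | CC1=C(C(=O)OC/C=C(\C)C=C)CCCC1=O
F4 | step 6 | (4R,5R)-4,5-diphenyl-1,3-dioxolane spiro-ketal at C5 of 9 | O=C1OC[C@H]2C(C)=CC[C@]3(C)C4(O[C@H](c5ccccc5)[C@@H](c5ccccc5)O4)CCC[C@]123
F5 | step 6 | (4R,5R)-4,5-diphenyl-1,3-dioxolane spiro-ketal at C5 of the enantiomer of 9 | O=C1OC[C@@H]2C(C)=CC[C@@]3(C)C4(O[C@H](c5ccccc5)[C@@H](c5ccccc5)O4)CCC[C@@]123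
F6 | step 7 | (1S,4aS,8aS)-1-(hydroxymethyl)-2,4a-dimethyl-8a-(pyrrolidine-1-carbonyl)-1,4,4a,6,7,8-hexahydronaphthalen-5-one | OC[C@H]1C(C)=CC[C@]2(C)C(=O)CCC[C@]12C(=O)N1CCCC1
F7 | step 7 | (1S,2R,4aS,8aS)-1-(hydroxymethyl)-2,4a-dimethyl-8a-(pyrrolidine-1-carbonyl)octahydronaphthalen-5-one | OC[C@H]1[C@H](C)CC[C@]2(C)C(=O)CCC[C@]12C(=O)N1CCCC1
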